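**Remarks on the chemistry (assumptions)**
- Compounds 1 and 6, carbon monoxide 9, benzyl bromide and the diazophosphonate of step 4 are taken as purchased.
- The sense of induction of the chiral carbene in step 6 cannot be read off in advance for a 2',6'-disubstituted flavone. The ligand antipode written is taken to give (2S); its mirror image, equally available, would be used otherwise.

## Analysis of the target

The target 16 is (2S)-5-hydroxy-2-(2-hydroxy-6-methoxyphenyl)-6,7,8-trimethoxychroman-4-one, a flavanone. A benzene ring A is fused to a dihydropyranone ring C (O1, C2, C3, C4, C4a, C8a), and an aryl ring B sits on C2. Ring A carries no hydrogen: C5 bears a phenol that is hydrogen-bonded to the C4 carbonyl, and C6, C7 and C8 bear methoxy groups. Ring B is oxygenated at both positions ortho to C2 (2'-OH and 6'-OMe).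

C2 is the only stereocentre and is S (priorities O1 > C1' > C3 > H), so there is no second centre to relate it to. It is a labile centre, because the C2–O1 bond is benzylic to an electron-rich ring and β to the ketone. Base can open ring C to the chalcone, a strong Lewis acid can ionise the bond, and the free 2'-phenol opens an ortho-quinone-methide pathway; each of these racemises C2.

The difficulties are therefore threefold: a hexasubstituted ring A in which one oxygen (C5) must be told from three others, the crowding that a di-ortho-substituted ring B places around C2, and the need to create C2 late and to treat it gently afterwards.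

The strategy rests on one structural feature. C4 is a single carbonyl carbon that bridges C4a and C3, and O1 sits on C8a next to C4a. Ring C is therefore the sum of an ortho-iodophenol, a one-carbon carbonyl unit and an aryl acetylene. Because ring A is fully substituted, the iodophenol needed is the only monoiodide its parent phenol can give. The peri relation of the C5 methoxy group to C4=O later singles out that one methyl ether for cleavage.

## Retrosynthetic reasoning

**16 ⇒ 15 (O–benzyl bond of ring B).** The 2'-phenol is unmasked last. Once it is free, the ortho-quinone-methide route to racemisation exists, so the final operation should be neutral. A benzyl ether removed by hydrogenolysis meets that condition and survives everything before it.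

**15 ⇒ 14 (O–CH3 bond at C5).** The four A-ring oxygens are carried as methyl ethers, and only the C5 ether is cut. It alone can form a six-membered chelate with the C4 carbonyl around a boron Lewis acid, so the selection comes from the substrate. What is gained is that ring A can come from a symmetrical tetramethoxybenzene with no early differentiation of C5.

**14 ⇒ 13 ⇒ 12 (C2–H and C3–H bonds; redox at C4).** The stereocentre is traced back to the planar, achiral flavone 12. The forward reaction has to deliver hydrogen to one face of C2=C3. The catalyst chosen for this reduces the ketone as well, giving flavanol 13, so a re-oxidation to 14 follows. The C4 carbinol centre is transient and its configuration is irrelevant. Cutting here means everything up to 12 is achiral and robust.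

**12 ⇒ 5 + 8 + 9 (C4a–C4, C4–C3 and O1–C2; ring C).** All three bonds of ring C that do not belong to ring A or the acetylene are cut at once. Forward, palladium carries carbon monoxide 9 into the C–I bond of iodophenol 5 and acylates alkyne 8 to give ynone 10. A secondary amine then turns 10 into enaminone 11, which closes to 12. This cut is preferred to an aldol or acyl-transfer construction because it needs no acetophenone or benzoic acid on the crowded ring A. It also joins two fragments of similar size in one flask. The forward reaction must take up CO before it alkynylates, and must close the six-membered rather than the five-membered ring.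

**5 ⇒ 4 ⇒ 1 (C–I, then C–O).** The iodine of 5 goes onto the one free ring position of phenol 4, so regiochemistry is not an issue. Phenol 4 comes from 1 by replacing one of its two equivalent ring hydrogens with hydroxyl, through aryllithium 2 and boronate 3 in one flask.

**8 ⇒ 7 ⇒ 6 (C≡C, then O–benzyl).** The ethynyl group of 8 is the formyl group of 7 plus one carbon (diazophosphonate homologation). Aldehyde 7 is the benzyl ether of commercial 6, which already has the 2-oxy-6-methoxy pattern of ring B.

## Alternatives that were turned down

**Alternative 1: carbene-catalysed closure of C3–C4.**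
- Disconnection: the C3–C4 bond.
- Forward key step: an N-heterocyclic carbene adds to the aldehyde of tosylate A2. The resulting Breslow intermediate, an acyl-anion equivalent, displaces the primary tosylate intramolecularly and closes ring C as ketone A1, which is the same compound as 14.
- For: ring C arrives at the ketone oxidation level with C2 already in place. The hydrogenation and re-oxidation pair of the chosen route would be saved, and the stereocentre would be made on a small molecule where its purity can be checked early. On these two points this alternative is the stronger one.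
- Against: A2 needs the O1–C2 ether between a phenol flanked on both sides and a secondary benzylic carbon with two ortho oxygens. Invertive etherification at such a centre competes with ionisation to a well-stabilised benzylic cation, so enantiopurity can be lost before the key step. The aldehyde of A2 is electron-rich and di-ortho-substituted, so carbene addition is slow. The base that frees the carbene can instead eliminate the tosylate to an enol ether. The C5 demethylation and the debenzylation remain, so the end game is no shorter.
- Comparison: the chosen route keeps every intermediate achiral up to 12 and forms three bonds in one flask from two simple arenes. Its stereochemical risk lies in one catalytic step that has a resolution as back-up.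

**Alternative 2: ring A from a squarate-derived cyclobutenone.**
- Disconnection: ring A itself, with C4a–C5 as the last bond formed.
- Forward key step: a dihydropyran lithiated at its enol-ether carbon (the future C8a) adds to dimethyl squarate A4, and the carbinol is methylated. Thermolysis opens the cyclobutenone (4π) to a dienylketene, which closes (6π) and tautomerises to phenol A3.
- For: the C5 hydroxyl emerges free and distinct from the three methoxy groups by construction, so no selective demethylation is needed. The stereocentre is set early on a simple pyran. In differentiating C5 this alternative is stronger than the chosen route.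
- Against: lithiation of the enol ether must win over deprotonation at the benzylic, allylic C2–H and at the benzyl ether. A3 is an ortho-hydroxybenzyl silyl ether formed above 100 °C, which is set up for elimination to an ortho-quinone methide. After the key step, C4 must be desilylated and oxidised in the presence of a free para-methoxyphenol that is itself easily oxidised to a quinone. The count is long: about four steps to the pyran, then addition, methylation, thermolysis, desilylation, oxidation and debenzylation.
- Comparison: the chosen route takes the same ring A from a commercial tetraoxygenated benzene in two steps. It pays for the C5 differentiation with one chelation-controlled demethylation.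

**Alternative 3: ring B grown on the stereocentre by Danheiser benzannulation.**
- Disconnection: ring B, through C1'–C2', C5'–C6' and C2'–C3'.
- Forward key step: cyclobutenone A6 is heated with methoxyalkyne A7. A6 opens to vinylketene, which adds [2+2] to the electron-rich alkyne. The new cyclobutenone reopens, and 6π closure with tautomerisation gives phenol A5, with the hydroxyl at C2' and the methoxy group at C6'.
- For: the two oxygens of ring B come out differentiated and regiodefined with no protecting group. No crowded aryl group is present when C2 is made. In protecting-group economy on ring B this alternative is stronger.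
- Against: in A7 the stereocentre is propargylic, bonded to O1 and β to the ketone. At the 80–140 °C the annulation needs, ring opening by retro-oxa-Michael reaction would racemise it. There is no short, reliable entry to an enantioenriched 2-(alkoxyethynyl)chromanone. A6 is volatile and polymerises readily. Ring A must still be built, with C5 protected differently from its neighbours.
- Comparison: the chosen route takes ring B from a commercial aldehyde in two steps and joins it in a reaction that creates no stereocentre and needs no heat-sensitive partner. The B-ring benzyl ether it needs is removed in the one final neutral step.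

Key step: step 5

## Route

**Step 1**
Reactants: 1 1,2,3,4-tetramethoxybenzene
Product: 4 2,3,4,5-tetramethoxyphenol, via aryllithium 2 (not isolated), via dimethyl arylboronate 3 (not isolated)
Conditions: n-BuLi, TMEDA, THF, 0 °C; B(OMe)3, −78 °C → rt; AcOH, 30% aq. H2O2, 0 °C → rt
Reagents that add atoms: hydrogen peroxide, OO
Why: Directed ortho-metalation; the two ring hydrogens of 1 are equivalent and each is ortho to a methoxy group, so one aryllithium forms, and borylation followed by peroxide oxidation (aryl shift from boron to oxygen) should give the phenol.

**Step 2**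
Reactants: 4 2,3,4,5-tetramethoxyphenol
Product: 5 2-iodo-3,4,5,6-tetramethoxyphenol
Conditions: NIS, MeCN, 0 °C, dark
Reagents that add atoms: N-iodosuccinimide, O=C1CCC(=O)N1I
Why: Electrophilic aromatic iodination of a strongly activated phenol; the only unsubstituted ring carbon is ortho to the hydroxyl, so a single monoiodide is possible.

**Step 3**
Reactants: 6 2-hydroxy-6-methoxybenzaldehyde
Product: 7 2-(benzyloxy)-6-methoxybenzaldehyde
Conditions: BnBr, K2CO3, DMF, 60 °C
Reagents that add atoms: benzyl bromide, BrCc1ccccc1
Why: Williamson ether synthesis; the phenoxide is alkylated by a primary benzylic bromide, and warming overcomes the hydrogen bond to the aldehyde.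

**Step 4**
Reactants: 7 2-(benzyloxy)-6-methoxybenzaldehyde
Product: 8 1-(benzyloxy)-2-ethynyl-3-methoxybenzene
Conditions: dimethyl (1-diazo-2-oxopropyl)phosphonate, K2CO3, MeOH, 0 °C → rt
Reagents that add atoms: dimethyl (1-diazo-2-oxopropyl)phosphonate, COP(=O)(OC)C(=[N+]=[N-])C(C)=O
Why: Seyferth–Gilbert homologation in its Ohira–Bestmann form; methanolysis frees the diazomethylphosphonate anion, which olefinates the aldehyde, and loss of N2 with a 1,2-hydrogen shift gives the terminal alkyne under conditions that leave both ethers untouched.

**Step 5 (key step)**
Reactants: 5 2-iodo-3,4,5,6-tetramethoxyphenol; 8 1-(benzyloxy)-2-ethynyl-3-methoxybenzene; 9 carbon monoxide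
Product: 12 2-[2-(benzyloxy)-6-methoxyphenyl]-5,6,7,8-tetramethoxy-4H-chromen-4-one, via ortho-hydroxyaryl ynone 10 (not isolated), via diethylamino enone 11 (not isolated)
Conditions: PdCl2(dppf) (5 mol %), CO (10 bar), Et3N, THF, 60 °C; then vent, Et2NH, 50 °C
Reagents that add atoms: none
Why: Zerovalent palladium, formed from PdCl2(dppf) under CO and amine, inserts into the C–I bond of 5; CO migrates into the electron-rich aryl–palladium bond, and the acylpalladium iodide takes up the acetylide of 8 (amine base, no copper) and reductively eliminates ynone 10, which fixes C4a–C4 and C4–C3. Diethylamine is added only after the coupling, so that it cannot trap the acylpalladium as an amide; it adds to the ynone at C2 to give enaminone 11, and the neighbouring phenol attacks the same carbon and expels the amine, forming O1–C2. The closest known reaction type is the palladium-catalysed carbonylative Sonogashira coupling of 2-iodophenols with terminal arylalkynes followed by amine-mediated cyclisation to flavones. Ring C closes in the 6-endo mode (6-endo-dig in formal terms on 10, 6-endo-trig addition–elimination on 11), and no stereocentre is formed. Carbonylative coupling must win over direct alkynylation, which would lead to a benzofuran; CO pressure and the fast CO insertion of a di-ortho-substituted, electron-rich aryl–palladium species should secure this. The 6-endo closure must win over 5-exo closure to the aurone; the enaminone route should secure this, since C2 is then the only electrophilic carbon. The regiochemistry is fixed because 5 has a single C–I bond with the hydroxyl on the adjacent carbon.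

**Step 6**
Reactants: 12 2-[2-(benzyloxy)-6-methoxyphenyl]-5,6,7,8-tetramethoxy-4H-chromen-4-one
Product: 13 (2S,4S)-2-[2-(benzyloxy)-6-methoxyphenyl]-5,6,7,8-tetramethoxychroman-4-ol
Conditions: [Ru(cod)(2-methylallyl)2] (5 mol %), (R,R)-SINpEt·HBF4 (10 mol %), KOtBu (15 mol %), hexane, 70 °C (catalyst formation); then 12, H2 (100 bar), toluene, 25–40 °C
Reagents that add atoms: none
Why: Ruthenium–NHC-catalysed enantioselective hydrogenation of a flavone; the chiral carbene with its 1-(1-naphthyl)ethyl arms controls which face of C2=C3 receives hydrogen and so sets C2 as S, while the ketone is reduced as well, expected mainly cis (4S), a centre that step 7 removes. The benzenoid rings and the benzyl ether should not be reduced by this catalyst; 13 is acid-sensitive and is carried on without delay.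

**Step 7**
Reactants: 13 (2S,4S)-2-[2-(benzyloxy)-6-methoxyphenyl]-5,6,7,8-tetramethoxychroman-4-ol
Product: 14 (S)-2-[2-(benzyloxy)-6-methoxyphenyl]-5,6,7,8-tetramethoxychroman-4-one
Conditions: Dess–Martin periodinane, NaHCO3, CH2Cl2, 0 °C → rt
Reagents that add atoms: none
Why: Dess–Martin oxidation of the benzylic secondary alcohol under buffered conditions; C2 is not α to the new carbonyl and can lose its configuration only by ring opening, which neutral conditions avoid, and any C4 epimer of 13 converges on 14.

**Step 8**
Reactants: 14 (S)-2-[2-(benzyloxy)-6-methoxyphenyl]-5,6,7,8-tetramethoxychroman-4-one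
Product: 15 (S)-2-[2-(benzyloxy)-6-methoxyphenyl]-5-hydroxy-6,7,8-trimethoxychroman-4-one
Conditions: BCl3 (1.5 equiv), CH2Cl2, −78 → −20 °C; then H2O
Reagents that add atoms: none
Why: Chelation-directed ether cleavage; BCl3 binds the C4 carbonyl and the peri C5 methoxy oxygen in a six-membered chelate and chloride removes that methyl group, while the non-chelated methyl ethers and the benzyl ether should react much more slowly at low temperature. Hydrolysis of the boron chelate frees the C5 phenol, and the short, cold exposure is meant to leave C2–O1 intact.

**Step 9**
Reactants: 15 (S)-2-[2-(benzyloxy)-6-methoxyphenyl]-5-hydroxy-6,7,8-trimethoxychroman-4-one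
Product: 16 (S)-5-hydroxy-2-(2-hydroxy-6-methoxyphenyl)-6,7,8-trimethoxychroman-4-one
Conditions: H2 (1 atm), 10% Pd/C, EtOAc, rt
Reagents that add atoms: none
Why: Hydrogenolysis of the primary benzyl ether on Pd/C under neutral conditions; the hindered secondary C2–O1 bond and the chelated aryl ketone should survive at 1 atm, and no acid or base is present that could open ring C and racemise C2.

## Compound list

1 | 1,2,3,4-tetramethoxybenzene | COc1ccc(OC)c(OC)c1OC | starting material
2 | (2,3,4,5-tetramethoxyphenyl)lithium | [Li]c1cc(OC)c(OC)c(OC)c1OC | intermediate (not isolated)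
3 | dimethyl (2,3,4,5-tetramethoxyphenyl)boronate | COB(OC)c1cc(OC)c(OC)c(OC)c1OC | intermediate (not isolated)
4 | 2,3,4,5-tetramethoxyphenol | COc1cc(O)c(OC)c(OC)c1OC | intermediate
5 | 2-iodo-3,4,5,6-tetramethoxyphenol | COc1c(O)c(I)c(OC)c(OC)c1OC | intermediate
6 | 2-hydroxy-6-methoxybenzaldehyde | COc1cccc(O)c1C=O | starting material
7 | 2-(benzyloxy)-6-methoxybenzaldehyde | COc1cccc(OCc2ccccc2)c1C=O | intermediate
8 | 1-(benzyloxy)-2-ethynyl-3-methoxybenzene | COc1cccc(OCc2ccccc2)c1C#C | intermediate
9 | carbon monoxide | [C-]#[O+] | starting material
10 | 3-[2-(benzyloxy)-6-methoxyphenyl]-1-(2-hydroxy-3,4,5,6-tetramethoxyphenyl)prop-2-yn-1-one | COc1cccc(OCc2ccccc2)c1C#CC(=O)c1c(O)c(OC)c(OC)c(OC)c1OC | intermediate (not isolated)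
11 | (E)-3-[2-(benzyloxy)-6-methoxyphenyl]-3-(diethylamino)-1-(2-hydroxy-3,4,5,6-tetramethoxyphenyl)prop-2-en-1-one (the Z isomer would close in the same way) | CCN(CC)/C(=C/C(=O)c1c(O)c(OC)c(OC)c(OC)c1OC)c1c(OC)cccc1OCc1ccccc1 | intermediate (not isolated)
12 | 2-[2-(benzyloxy)-6-methoxyphenyl]-5,6,7,8-tetramethoxy-4H-chromen-4-one | COc1cccc(OCc2ccccc2)c1-c1cc(=O)c2c(OC)c(OC)c(OC)c(OC)c2o1 | intermediate
13 | (2S,4S)-2-[2-(benzyloxy)-6-methoxyphenyl]-5,6,7,8-tetramethoxychroman-4-ol | COc1cccc(OCc2ccccc2)c1[C@@H]1C[C@H](O)c2c(OC)c(OC)c(OC)c(OC)c2O1 | intermediate
14 | (S)-2-[2-(benzyloxy)-6-methoxyphenyl]-5,6,7,8-tetramethoxychroman-4-one | COc1cccc(OCc2ccccc2)c1[C@@H]1CC(=O)c2c(OC)c(OC)c(OC)c(OC)c2O1 | intermediate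
15 | (S)-2-[2-(benzyloxy)-6-methoxyphenyl]-5-hydroxy-6,7,8-trimethoxychroman-4-one | COc1cccc(OCc2ccccc2)c1[C@@H]1CC(=O)c2c(O)c(OC)c(OC)c(OC)c2O1 | intermediate
16 | (S)-5-hydroxy-2-(2-hydroxy-6-methoxyphenyl)-6,7,8-trimethoxychroman-4-one | COc1cccc(O)c1[C@@H]1CC(=O)c2c(O)c(OC)c(OC)c(OC)c2O1 | target

## Step count and least certain steps

Total: 9 steps. Longest linear sequence: 7 steps (steps 1, 2, 5, 6, 7, 8, 9 from 1; equally steps 3, 4, 5, 6, 7, 8, 9 from 6).

**Step 5 (key step).** The most likely failures are these:
- Alkynylation without CO uptake, which after cyclisation gives a benzofuran.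
- Premature 5-exo closure of the ynone under the tertiary amine, before the secondary amine is added.
- Slow turnover, because both partners are di-ortho-substituted.

The fallback gives up the carbonylation for a classical aldol construction. It sets out from 4 and 7. Friedel–Crafts acetylation of 4 at its only free position (AcOH, BF3·OEt2, 90 °C) should give 1-(2-hydroxy-3,4,5,6-tetramethoxyphenyl)ethan-1-one F1. Claisen–Schmidt condensation of F1 with 7 (KOH, EtOH, rt) should give (E)-3-[2-(benzyloxy)-6-methoxyphenyl]-1-(2-hydroxy-3,4,5,6-tetramethoxyphenyl)prop-2-en-1-one F2. Oxidative cyclisation (catalytic I2, DMSO, 120 °C) then closes ring C, and the route is rejoined at 12.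

**Step 6.** The 2',6'-disubstituted ring B is twisted out of the chromone plane and screens both faces of C2. Facial selectivity may therefore be poor or conversion incomplete, and forcing the reaction risks partial reduction of an arene. The fallback makes the centre without selectivity and then resolves it. It sets out from 12. Conjugate reduction with LiBH(s-Bu)3 (THF, −78 °C) should give racemic 2-[2-(benzyloxy)-6-methoxyphenyl]-5,6,7,8-tetramethoxychroman-4-one F3. Kinetic resolution by asymmetric transfer hydrogenation ([Cp*RhCl(TsDPEN)], HCO2H/Et3N, EtOAc, rt) follows, using the catalyst antipode that reduces the (2R) ketone. This consumes that enantiomer as (2R,4R)-2-[2-(benzyloxy)-6-methoxyphenyl]-5,6,7,8-tetramethoxychroman-4-ol F4 and leaves the (S) ketone, so the route is rejoined at 14. F4 can be oxidised and racemised with base back to F3 for recycling.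

**Step 8.** Two processes threaten this step:
- Loss of configurational integrity, through Lewis-acid-induced opening of ring C at the electron-rich benzylic C2–O1 bond.
- Partial loss of the benzyl ether, which complicates isolation.

The fallback moves the demethylation to the achiral flavone and replaces the C5 methyl by benzyl, so that no Lewis acid meets the stereocentre. It sets out from 12. BCl3 (CH2Cl2, −78 → 0 °C) should give 2-[2-(benzyloxy)-6-methoxyphenyl]-5-hydroxy-6,7,8-trimethoxy-4H-chromen-4-one F5. Benzylation (BnBr, K2CO3, DMF, 70 °C) should give 5-(benzyloxy)-2-[2-(benzyloxy)-6-methoxyphenyl]-6,7,8-trimethoxy-4H-chromen-4-one F6, and would also restore any ring-B benzyl group lost in the previous operation. Hydrogenation as in step 6 should give (2S,4S)-5-(benzyloxy)-2-[2-(benzyloxy)-6-methoxyphenyl]-6,7,8-trimethoxychroman-4-ol F7. Oxidation as in step 7 should give (S)-5-(benzyloxy)-2-[2-(benzyloxy)-6-methoxyphenyl]-6,7,8-trimethoxychroman-4-one F8. Hydrogenolysis (H2, Pd/C, EtOAc, rt) removes both benzyl ethers, and the route is rejoined at 16.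

**Step 2.** The substrate is an electron-rich para-methoxyphenol, and the iodinating agent may oxidise it towards a quinone instead of substituting it. The fallback replaces electrophilic substitution by directed metalation on a protected phenol. It sets out from 4. MOMCl with i-Pr2NEt (CH2Cl2) should give 1,2,3,4-tetramethoxy-5-(methoxymethoxy)benzene F9. Lithiation of the single ring hydrogen, flanked by two directing oxygens (n-BuLi, THF, −78 → 0 °C), and quenching with I2 should give 1-iodo-2,3,4,5-tetramethoxy-6-(methoxymethoxy)benzene F10. Acetal cleavage (HCl, MeOH, 40 °C) rejoins the route at 5.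

**Step 1.** Metalation may be incomplete, or the peroxide may oxidise the product phenol further. The fallback introduces the oxygen through a formyl group. It sets out from 1. Rieche formylation (Cl2CHOMe, TiCl4, CH2Cl2, 0 °C) should give 2,3,4,5-tetramethoxybenzaldehyde F11. Baeyer–Villiger oxidation (mCPBA, CH2Cl2) should give 2,3,4,5-tetramethoxyphenyl formate F12. Methanolysis (K2CO3, MeOH) rejoins the route at 4.

## Further compounds

F1 | step 5 | 1-(2-hydroxy-3,4,5,6-tetramethoxyphenyl)ethan-1-one | CC(=O)c1c(O)c(OC)c(OC)c(OC)c1OC
F2 | step 5 | (E)-3-[2-(benzyloxy)-6-methoxyphenyl]-1-(2-hydroxy-3,4,5,6-tetramethoxyphenyl)prop-2-en-1-one | COc1cccc(OCc2ccccc2)c1/C=C/C(=O)c1c(O)c(OC)c(OC)c(OC)c1OC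
F3 | step 6 | racemic 2-[2-(benzyloxy)-6-methoxyphenyl]-5,6,7,8-tetramethoxychroman-4-one | COc1cccc(OCc2ccccc2)c1C1CC(=O)c2c(OC)c(OC)c(OC)c(OC)c2O1
F4 | step 6 | (2R,4R)-2-[2-(benzyloxy)-6-methoxyphenyl]-5,6,7,8-tetramethoxychroman-4-ol | COc1cccc(OCc2ccccc2)c1[C@H]1C[C@@H](O)c2c(OC)c(OC)c(OC)c(OC)c2O1
F5 | step 8 | 2-[2-(benzyloxy)-6-methoxyphenyl]-5-hydroxy-6,7,8-trimethoxy-4H-chromen-4-one | COc1cccc(OCc2ccccc2)c1-c1cc(=O)c2c(O)c(OC)c(OC)c(OC)c2o1
F6 | step 8 | 5-(benzyloxy)-2-[2-(benzyloxy)-6-methoxyphenyl]-6,7,8-trimethoxy-4H-chromen-4-one | COc1cccc(OCc2ccccc2)c1-c1cc(=O)c2c(OCc3ccccc3)c(OC)c(OC)c(OC)c2o1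
F7 | step 8 | (2S,4S)-5-(benzyloxy)-2-[2-(benzyloxy)-6-methoxyphenyl]-6,7,8-trimethoxychroman-4-ol | COc1cccc(OCc2ccccc2)c1[C@@H]1C[C@H](O)c2c(OCc3ccccc3)c(OC)c(OC)c(OC)c2O1
F8 | step 8 | (S)-5-(benzyloxy)-2-[2-(benzyloxy)-6-methoxyphenyl]-6,7,8-trimethoxychroman-4-one | COc1cccc(OCc2ccccc2)c1[C@@H]1CC(=O)c2c(OCc3ccccc3)c(OC)c(OC)c(OC)c2O1
F9 | step 2 | 1,2,3,4-tetramethoxy-5-(methoxymethoxy)benzene | COCOc1cc(OC)c(OC)c(OC)c1OC
F10 | step 2 | 1-iodo-2,3,4,5-tetramethoxy-6-(methoxymethoxy)benzene | COCOc1c(I)c(OC)c(OC)c(OC)c1OC
F11 | step 1 | 2,3,4,5-tetramethoxybenzaldehyde | COc1cc(C=O)c(OC)c(OC)c1OC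
F12 | step 1 | 2,3,4,5-tetramethoxyphenyl formate | COc1cc(OC=O)c(OC)c(OC)c1OC
A1 | alternative 1 | (S)-2-[2-(benzyloxy)-6-methoxyphenyl]-5,6,7,8-tetramethoxychroman-4-one | COc1cccc(OCc2ccccc2)c1[C@@H]1CC(=O)c2c(OC)c(OC)c(OC)c(OC)c2O1
A2 | alternative 1 | (R)-2-[2-(benzyloxy)-6-methoxyphenyl]-2-(2-formyl-3,4,5,6-tetramethoxyphenoxy)ethyl 4-methylbenzenesulfonate | COc1cccc(OCc2ccccc2)c1[C@@H](Oc1c(C=O)c(OC)c(OC)c(OC)c1OC)COS(=O)(=O)c1ccc(C)cc1
A3 | alternative 2 | (2S,4S)-2-[2-(benzyloxy)-6-methoxyphenyl]-4-[(tert-butyldimethylsilyl)oxy]-6,7,8-trimethoxychroman-5-ol | COc1cccc(OCc2ccccc2)c1[C@@H]1C[C@H](O[Si](C)(C)C(C)(C)C)c2c(O)c(OC)c(OC)c(OC)c2O1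
A4 | alternative 2 | dimethyl squarate (3,4-dimethoxycyclobut-3-ene-1,2-dione) | COC1=C(OC)C(=O)C1=O
A5 | alternative 3 | (S)-5-(benzyloxy)-2-(2-hydroxy-6-methoxyphenyl)-6,7,8-trimethoxychroman-4-one | COc1cccc(O)c1[C@@H]1CC(=O)c2c(OCc3ccccc3)c(OC)c(OC)c(OC)c2O1
A6 | alternative 3 | cyclobut-2-en-1-one | O=C1C=CC1
A7 | alternative 3 | (S)-5-(benzyloxy)-6,7,8-trimethoxy-2-(methoxyethynyl)chroman-4-one | COC#C[C@@H]1CC(=O)c2c(OCc3ccccc3)c(OC)c(OC)c(OC)c2O1
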